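Both ring–chain single bonds (C6–C7 and C6′–C7′, sp2–sp2) are cut; the last one made is C6′–C7′, by Suzuki–Miyaura coupling of a C36 polyenyl pinacol boronate (ring A plus the C7–C7′ nonaene) with the ring B enol triflate carrying the free allylic diol.
Enabling feature: in ring B (as in ring A) the tetrasubstituted C5′=C6′ alkene lies between the quaternary C1′ and the methyl-bearing C5′, so C6′ maps onto the carbonyl carbon of a 2,2,6-trimethylcyclohexanone that can enolize in one direction only and gives a single enol triflate; C7′ is the (E)-alkenyl end of the chain.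
The twofold-symmetric C7–C7′ nonaene comes in one step from the C20 dialdehyde C8–C8′ (crocetin dialdehyde) by two-fold Takai–Utimoto boryl-olefination, and is coupled first with the ring A triflate (C6–C7), then with the ring B triflate.
C2 (R) and C2′ (S) have opposite spatial sense, so the two antipodes of one ketone are made from 2-methylcyclohex-2-enone by copper-catalysed asymmetric conjugate addition/enolate methylation with the two ligand antipodes; the side chains follow by cross-metathesis (2-methylbut-2-ene for prenyl, 2-methylenepropane-1,3-diyl diacetate for the diol end).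
No ring is formed in the route: both cyclohexene rings are carried in from 2-methylcyclohex-2-enone; order of assembly is ring A, linchpin, ring B.

Key step: step 14

Remark: carotenoid numbering is used for the target (ring A = prenyl end, C1–C6; chain C7–C15 and C15′–C7′; ring B = diol end, C1′–C6′).
Remark: crocetin dialdehyde, Cl2CHBpin and 2-methylenepropane-1,3-diyl diacetate are taken as purchasable.
Assumption: the sense of induction of the copper–NHC catalyst with this Grignard reagent is to be assigned on the first run; "antipode a" of the ligand (step 1) is the one that leads to the R-configured ring A, "antipode b" (step 8) is its mirror image.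
Remark: within each ring series the CIP descriptor of the ring stereocenter switches between R and S only because the ranking of the side chain against the ring CH2 changes; the spatial arrangement set in steps 1 and 8 is never altered.

Step 1
Reactants: 1 2-methylcyclohex-2-en-1-one
Product: 3 (3R)-3-(but-3-en-1-yl)-2,2-dimethylcyclohexan-1-one, via bromomagnesium enolate 2 (not isolated)
Conditions: CH2=CHCH2CH2MgBr (1.3 equiv), Cu(OTf)2 (3 mol%), chiral N-mesityl-N′-(hydroxyalkyl)imidazolinium hexafluorophosphate (leucinol-derived NHC precursor, antipode a, 4 mol%), Et2O, −30 to 0 °C; then MeI (5 equiv), DMPU, 0 °C to rt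
Reagents that add atoms: but-3-enylmagnesium bromide, C=CCC[Mg]Br; iodomethane, CI
Why: Copper–NHC-catalysed asymmetric conjugate addition of a Grignard reagent to an α-substituted cyclic enone, in which the chiral ligand decides the face of C3 that is attacked and so sets the only stereocenter, followed by C-methylation of the regiodefined magnesium enolate at C2 (conjugate addition–enolate trapping) to build the gem-dimethyl carbon.

Step 2
Reactants: 3 (3R)-3-(but-3-en-1-yl)-2,2-dimethylcyclohexan-1-one
Product: 5 (3S,6RS)-3-(but-3-en-1-yl)-2,2,6-trimethylcyclohexan-1-one, via lithium enolate 4 (not isolated)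
Conditions: LiN(i-Pr)2 (1.1 equiv), THF, −78 °C; MeI (1.5 equiv), −78 to 0 °C
Reagents that add atoms: iodomethane, CI
Why: C2 is quaternary, so kinetic deprotonation and methylation (lithium enolate alkylation) can occur only at C6; the new C6 center forms as a mixture of epimers, which is without consequence because C6 becomes sp2 in step 4.

Step 3
Reactants: 5 (3S,6RS)-3-(but-3-en-1-yl)-2,2,6-trimethylcyclohexan-1-one
Product: 6 (3R,6RS)-3-[(2E)-but-2-en-1-yl]-2,2,6-trimethylcyclohexan-1-one (mainly E; any Z isomer is carried on)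
Conditions: Pd(dba)2 (1 mol%), P(t-Bu)3 (1 mol%), i-PrCOCl (1 mol%), toluene, 80 °C
Reagents that add atoms: none
Why: A bulky palladium hydride formed in situ moves the terminal double bond by one position through hydropalladation and β-hydride elimination (selective 1-alkene to 2-alkene isomerization), turning the homoallyl into a crotyl group without touching C3; the E/Z ratio does not matter for the later metathesis.

Step 4
Reactants: 6 (3R,6RS)-3-[(2E)-but-2-en-1-yl]-2,2,6-trimethylcyclohexan-1-one
Product: 8 (5R)-5-[(2E)-but-2-en-1-yl]-2,6,6-trimethylcyclohex-1-en-1-yl trifluoromethanesulfonate, via lithium enolate 7 (not isolated)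
Conditions: LiN(i-Pr)2 (1.2 equiv), THF, −78 to 0 °C; PhNTf2 (1.2 equiv), 0 °C to rt
Reagents that add atoms: N-phenylbis(trifluoromethanesulfonimide), O=S(=O)(N(c1ccccc1)S(=O)(=O)C(F)(F)F)C(F)(F)F
Why: The ketone has a single α-hydrogen (C6), so enolization and O-sulfonylation (enol triflate formation) can give only the tetrasubstituted enol triflate of the 2,6,6-trimethylcyclohexenyl type.

Step 5
Reactants: 8 (5R)-5-[(2E)-but-2-en-1-yl]-2,6,6-trimethylcyclohex-1-en-1-yl trifluoromethanesulfonate
Product: 9 (5R)-2,6,6-trimethyl-5-(3-methylbut-2-en-1-yl)cyclohex-1-en-1-yl trifluoromethanesulfonate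
Conditions: second-generation Grubbs catalyst (H2IMes)(PCy3)Cl2Ru=CHPh (5 mol%), 2-methylbut-2-ene/CH2Cl2, 40 °C
Reagents that add atoms: 2-methylbut-2-ene, CC=C(C)C
Why: Olefin cross-metathesis with 2-methylbut-2-ene exchanges the ethylidene end of the crotyl group for isopropylidene to give the prenyl group, while the tetrasubstituted enol triflate alkene is inert to the ruthenium carbene.

Step 6
Reactants: 10 crocetin dialdehyde
Product: 12 2,2′-[(1E,3E,5E,7E,9E,11E,13E,15E,17E)-3,7,12,16-tetramethyloctadeca-1,3,5,7,9,11,13,15,17-nonaene-1,18-diyl]bis(4,4,5,5-tetramethyl-1,3,2-dioxaborolane), via boryl octaenal 11 (not isolated)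
Conditions: Cl2CHBpin (4 equiv), CrCl2 (16 equiv), LiI (8 equiv), THF, rt, dark
Reagents that add atoms: 2-(dichloromethyl)-4,4,5,5-tetramethyl-1,3,2-dioxaborolane, ClC(Cl)B1OC(C)(C)C(C)(C)O1
Why: Two-fold Takai–Utimoto boryl-olefination, in which the geminal dichromium carbenoid made from Cl2CHBpin adds to each aldehyde and eliminates to the (E)-alkenylboronate, adds C7 and C7′ with E geometry and leaves the all-E heptaene of 10 untouched.

Step 7
Reactants: 9 ring A prenyl enol triflate (1 equiv); 12 C22 bis-boronate (3 equiv)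
Product: 13 2-[(1E,3E,5E,7E,9E,11E,13E,15E,17E)-3,7,12,16-tetramethyl-18-[(5R)-2,6,6-trimethyl-5-(3-methylbut-2-en-1-yl)cyclohex-1-en-1-yl]octadeca-1,3,5,7,9,11,13,15,17-nonaen-1-yl]-4,4,5,5-tetramethyl-1,3,2-dioxaborolane
Conditions: Pd(OAc)2 (5 mol%), SPhos (10 mol%), K3PO4 (3 equiv), THF/H2O (5:1), 40 °C, argon, dark; excess 12 recovered by chromatography
Reagents that add atoms: none
Why: Suzuki–Miyaura coupling of the hindered enol triflate with one of the two equivalent alkenylboronate ends forms the C6–C7 bond with retention of the E geometry; the threefold excess of the symmetric bis-boronate biases the statistics toward mono-coupling and the C7′ boronate is kept for step 14.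

Step 8
Reactants: 1 2-methylcyclohex-2-en-1-one
Product: 15 (3S)-3-(but-3-en-1-yl)-2,2-dimethylcyclohexan-1-one, via bromomagnesium enolate 14 (not isolated)
Conditions: CH2=CHCH2CH2MgBr (1.3 equiv), Cu(OTf)2 (3 mol%), the same imidazolinium hexafluorophosphate as in step 1 but antipode b (4 mol%), Et2O, −30 to 0 °C; then MeI (5 equiv), DMPU, 0 °C to rt
Reagents that add atoms: but-3-enylmagnesium bromide, C=CCC[Mg]Br; iodomethane, CI
Why: The same copper–NHC-catalysed asymmetric conjugate addition–enolate methylation as in step 1, where the mirror-image ligand directs the Grignard reagent to the opposite face of C3 and so sets the stereocenter of ring B.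

Step 9
Reactants: 15 (3S)-3-(but-3-en-1-yl)-2,2-dimethylcyclohexan-1-one
Product: 17 (3R,6RS)-3-(but-3-en-1-yl)-2,2,6-trimethylcyclohexan-1-one, via lithium enolate 16 (not isolated)
Conditions: LiN(i-Pr)2 (1.1 equiv), THF, −78 °C; MeI (1.5 equiv), −78 to 0 °C
Reagents that add atoms: iodomethane, CI
Why: Lithium enolate alkylation at C6, the only enolizable position; the C6 epimer mixture is without consequence because C6 becomes sp2 in step 11.

Step 10
Reactants: 17 (3R,6RS)-3-(but-3-en-1-yl)-2,2,6-trimethylcyclohexan-1-one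
Product: 18 (3S,6RS)-3-[(2E)-but-2-en-1-yl]-2,2,6-trimethylcyclohexan-1-one (mainly E; any Z isomer is carried on)
Conditions: Pd(dba)2 (1 mol%), P(t-Bu)3 (1 mol%), i-PrCOCl (1 mol%), toluene, 80 °C
Reagents that add atoms: none
Why: Selective one-position alkene isomerization by an in situ palladium hydride, as in step 3, gives the crotyl group without touching C3.

Step 11
Reactants: 18 (3S,6RS)-3-[(2E)-but-2-en-1-yl]-2,2,6-trimethylcyclohexan-1-one
Product: 20 (5S)-5-[(2E)-but-2-en-1-yl]-2,6,6-trimethylcyclohex-1-en-1-yl trifluoromethanesulfonate, via lithium enolate 19 (not isolated)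
Conditions: LiN(i-Pr)2 (1.2 equiv), THF, −78 to 0 °C; PhNTf2 (1.2 equiv), 0 °C to rt
Reagents that add atoms: N-phenylbis(trifluoromethanesulfonimide), O=S(=O)(N(c1ccccc1)S(=O)(=O)C(F)(F)F)C(F)(F)F
Why: Enol triflate formation from the only possible enolate, as in step 4, fixes the position of the later C5′=C6′ alkene.

Step 12
Reactants: 20 (5S)-5-[(2E)-but-2-en-1-yl]-2,6,6-trimethylcyclohex-1-en-1-yl trifluoromethanesulfonate
Product: 21 2-{2-[(1S)-2,2,4-trimethyl-3-(trifluoromethanesulfonyloxy)cyclohex-3-en-1-yl]ethylidene}propane-1,3-diyl diacetate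
Conditions: second-generation Hoveyda–Grubbs catalyst (H2IMes)Cl2Ru=CH(2-i-PrOC6H4) (10 mol%), 2-methylenepropane-1,3-diyl diacetate (5 equiv), CH2Cl2, 40 °C
Reagents that add atoms: 2-methylenepropane-1,3-diyl diacetate, C=C(COC(C)=O)COC(C)=O
Why: Olefin cross-metathesis of the crotyl alkene with the symmetric 1,1-disubstituted allylic diacetate gives the trisubstituted alkene, which has no E/Z issue because both CH2OAc groups are identical, with propene as volatile by-product and the enol triflate untouched.

Step 13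
Reactants: 21 ring B enol triflate diacetate
Product: 22 (5S)-5-[4-hydroxy-3-(hydroxymethyl)but-2-en-1-yl]-2,6,6-trimethylcyclohex-1-en-1-yl trifluoromethanesulfonate
Conditions: i-Bu2AlH (5 equiv), CH2Cl2, −78 °C; aqueous potassium sodium tartrate
Reagents that add atoms: none
Why: Low-temperature ester reduction with i-Bu2AlH cleaves both acetates without attacking the enol triflate, and it removes the allylic acetates, the only groups that zerovalent palladium could ionize in step 14.

Step 14
Reactants: 13 C36 polyenyl boronate (1.2 equiv); 22 ring B enol triflate diol (1 equiv)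
Product: 23 (2R,2′S)-2′-[4-hydroxy-3-(hydroxymethyl)but-2-en-1-yl]-2-(3-methylbut-2-en-1-yl)-β,β-carotene (all-E; CNP0213288.1)
Conditions: Pd(OAc)2 (5 mol%), SPhos (10 mol%), K3PO4 (3 equiv), THF/H2O (5:1), 40 °C, argon, dark
Reagents that add atoms: none
Why: Zerovalent palladium inserts into the C6′–O bond of enol triflate 22, phosphate-assisted transmetalation transfers the C7′ alkenyl group of boronate 13 with retention of its E geometry, and reductive elimination forms the C6′–C7′ bond (Suzuki–Miyaura coupling). The closest known reaction type is the coupling of 2,6,6-trimethylcyclohex-1-enyl triflates with dienyl and polyenyl boron reagents used for retinoids and carotenoids. No ring is closed and no stereocenter is made: C2 and C2′ were set in steps 1 and 8, are remote from the reacting carbons and cannot epimerize, and the position of the C5′=C6′ alkene is fixed by the triflate. The step needs chemoselectivity for the triflate over the two free allylic hydroxyl groups, which is secured because free alcohols, unlike the acetates removed in step 13, are not ionized by zerovalent palladium; it also needs retention of the all-E geometry, which is served by the mild temperature, exclusion of light and oxygen, and a bulky biaryl phosphine that speeds up coupling at the hindered carbon. In this one operation the last carbon–carbon bond is made, the conjugated undecaene chromophore is completed and the polar end group is attached without a protecting group, so no further step is needed.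

Compound list
1 | 2-methylcyclohex-2-en-1-one | CC1=CCCCC1=O | starting material
2 | bromomagnesium (3R)-3-(but-3-en-1-yl)-2-methylcyclohex-1-en-1-olate (not isolated) | C=CCC[C@H]1CCCC(O[Mg]Br)=C1C | intermediate
3 | (3R)-3-(but-3-en-1-yl)-2,2-dimethylcyclohexan-1-one | C=CCC[C@H]1CCCC(=O)C1(C)C | intermediate
4 | lithium (5S)-5-(but-3-en-1-yl)-6,6-dimethylcyclohex-1-en-1-olate (not isolated) | C=CCC[C@H]1CCC=C(O[Li])C1(C)C | intermediate
5 | (3S,6RS)-3-(but-3-en-1-yl)-2,2,6-trimethylcyclohexan-1-one | C=CCC[C@H]1CCC(C)C(=O)C1(C)C | intermediate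
6 | (3R,6RS)-3-[(2E)-but-2-en-1-yl]-2,2,6-trimethylcyclohexan-1-one | C/C=C/C[C@H]1CCC(C)C(=O)C1(C)C | intermediate
7 | lithium (5R)-5-[(2E)-but-2-en-1-yl]-2,6,6-trimethylcyclohex-1-en-1-olate (not isolated) | C/C=C/C[C@H]1CCC(C)=C(O[Li])C1(C)C | intermediate
8 | (5R)-5-[(2E)-but-2-en-1-yl]-2,6,6-trimethylcyclohex-1-en-1-yl trifluoromethanesulfonate | C/C=C/C[C@H]1CCC(C)=C(OS(=O)(=O)C(F)(F)F)C1(C)C | intermediate
9 | (5R)-2,6,6-trimethyl-5-(3-methylbut-2-en-1-yl)cyclohex-1-en-1-yl trifluoromethanesulfonate | CC(C)=CC[C@H]1CCC(C)=C(OS(=O)(=O)C(F)(F)F)C1(C)C | intermediate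
10 | crocetin dialdehyde, (2E,4E,6E,8E,10E,12E,14E)-2,6,11,15-tetramethylhexadeca-2,4,6,8,10,12,14-heptaenedial | O=C/C(C)=C/C=C/C(C)=C/C=C/C=C(C)/C=C/C=C(C)/C=O | starting material
11 | (2E,4E,6E,8E,10E,12E,14E,16E)-2,6,11,15-tetramethyl-17-(4,4,5,5-tetramethyl-1,3,2-dioxaborolan-2-yl)heptadeca-2,4,6,8,10,12,14,16-octaenal (not isolated) | O=C/C(C)=C/C=C/C(C)=C/C=C/C=C(C)/C=C/C=C(C)/C=C/B1OC(C)(C)C(C)(C)O1 | intermediate
12 | 2,2′-[(1E,3E,5E,7E,9E,11E,13E,15E,17E)-3,7,12,16-tetramethyloctadeca-1,3,5,7,9,11,13,15,17-nonaene-1,18-diyl]bis(4,4,5,5-tetramethyl-1,3,2-dioxaborolane) | CC1(C)OB(/C=C/C(C)=C/C=C/C(C)=C/C=C/C=C(C)/C=C/C=C(C)/C=C/B2OC(C)(C)C(C)(C)O2)OC1(C)C | intermediate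
13 | 2-[(1E,3E,5E,7E,9E,11E,13E,15E,17E)-3,7,12,16-tetramethyl-18-[(5R)-2,6,6-trimethyl-5-(3-methylbut-2-en-1-yl)cyclohex-1-en-1-yl]octadeca-1,3,5,7,9,11,13,15,17-nonaen-1-yl]-4,4,5,5-tetramethyl-1,3,2-dioxaborolane | CC(C)=CC[C@H]1CCC(C)=C(/C=C/C(C)=C/C=C/C(C)=C/C=C/C=C(C)/C=C/C=C(C)/C=C/B2OC(C)(C)C(C)(C)O2)C1(C)C | intermediate
14 | bromomagnesium (3S)-3-(but-3-en-1-yl)-2-methylcyclohex-1-en-1-olate (not isolated) | C=CCC[C@@H]1CCCC(O[Mg]Br)=C1C | intermediate
15 | (3S)-3-(but-3-en-1-yl)-2,2-dimethylcyclohexan-1-one | C=CCC[C@@H]1CCCC(=O)C1(C)C | intermediate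
16 | lithium (5R)-5-(but-3-en-1-yl)-6,6-dimethylcyclohex-1-en-1-olate (not isolated) | C=CCC[C@@H]1CCC=C(O[Li])C1(C)C | intermediate
17 | (3R,6RS)-3-(but-3-en-1-yl)-2,2,6-trimethylcyclohexan-1-one | C=CCC[C@@H]1CCC(C)C(=O)C1(C)C | intermediate
18 | (3S,6RS)-3-[(2E)-but-2-en-1-yl]-2,2,6-trimethylcyclohexan-1-one | C/C=C/C[C@@H]1CCC(C)C(=O)C1(C)C | intermediate
19 | lithium (5S)-5-[(2E)-but-2-en-1-yl]-2,6,6-trimethylcyclohex-1-en-1-olate (not isolated) | C/C=C/C[C@@H]1CCC(C)=C(O[Li])C1(C)C | intermediate
20 | (5S)-5-[(2E)-but-2-en-1-yl]-2,6,6-trimethylcyclohex-1-en-1-yl trifluoromethanesulfonate | C/C=C/C[C@@H]1CCC(C)=C(OS(=O)(=O)C(F)(F)F)C1(C)C | intermediate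
21 | 2-{2-[(1S)-2,2,4-trimethyl-3-(trifluoromethanesulfonyloxy)cyclohex-3-en-1-yl]ethylidene}propane-1,3-diyl diacetate | CC(=O)OCC(COC(C)=O)=CC[C@@H]1CCC(C)=C(OS(=O)(=O)C(F)(F)F)C1(C)C | intermediate
22 | (5S)-5-[4-hydroxy-3-(hydroxymethyl)but-2-en-1-yl]-2,6,6-trimethylcyclohex-1-en-1-yl trifluoromethanesulfonate | OCC(CO)=CC[C@@H]1CCC(C)=C(OS(=O)(=O)C(F)(F)F)C1(C)C | intermediate
23 | (2R,2′S)-2′-[4-hydroxy-3-(hydroxymethyl)but-2-en-1-yl]-2-(3-methylbut-2-en-1-yl)-β,β-carotene (all-E; CNP0213288.1) | CC(C)=CC[C@H]1CCC(C)=C(/C=C/C(C)=C/C=C/C(C)=C/C=C/C=C(C)/C=C/C=C(C)/C=C/C2=C(C)CC[C@@H](CC=C(CO)CO)C2(C)C)C1(C)C | target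

Total step count: 14
Longest linear sequence: 7 steps (steps 1, 2, 3, 4, 5, 7, 14; the ring B arm, steps 8 to 14, is equally long)

Steps most likely to fail

Step 14 (key step). Transmetalation at the hindered tetrasubstituted alkenylpalladium center may be slower than base-induced protodeboronation and E/Z isomerization of the long polyenyl boronate. The fallback moves both couplings to the base-free Stille manifold; it sets out from 10 (with 9 and 22) and comes back to the route at 23. Two-fold stannyl-olefination of 10 (Bu3SnCHBr2, CrCl2, LiI, THF/DMF, rt) should give (1E,3E,5E,7E,9E,11E,13E,15E,17E)-3,7,12,16-tetramethyl-1,18-bis(tributylstannyl)octadeca-1,3,5,7,9,11,13,15,17-nonaene F1. Stille coupling of an excess of this bis-stannane with 9 (Pd2(dba)3, AsPh3, NMP, 50 °C) should give the mono-stannane tributyl{(1E,3E,5E,7E,9E,11E,13E,15E,17E)-3,7,12,16-tetramethyl-18-[(5R)-2,6,6-trimethyl-5-(3-methylbut-2-en-1-yl)cyclohex-1-en-1-yl]octadeca-1,3,5,7,9,11,13,15,17-nonaen-1-yl}stannane F2. A second Stille coupling under the same conditions with 22 should give 23.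

Step 7. Statistical double coupling at both boronate ends, together with partial loss of the remaining boronate and a difficult separation of mono- and bis-coupled polyenes, may erode the supply of 13. The fallback desymmetrizes at the aldehyde stage instead; it sets out from 10 and comes back to the route at 13. Treatment of 10 with a limiting amount of Cl2CHBpin (CrCl2, LiI, THF) is stopped at the mono-olefination stage and 11 is isolated; dialdehyde, mono-aldehyde and bis-boronate differ clearly in polarity. Suzuki–Miyaura coupling of 11 with 9 under the conditions of step 7 should give the polyenal (2E,4E,6E,8E,10E,12E,14E,16E)-2,6,11,15-tetramethyl-17-[(5R)-2,6,6-trimethyl-5-(3-methylbut-2-en-1-yl)cyclohex-1-en-1-yl]heptadeca-2,4,6,8,10,12,14,16-octaenal F3, in which the triflate meets a single boron end. Takai–Utimoto boryl-olefination of this aldehyde (Cl2CHBpin, CrCl2, LiI, THF) should then give 13.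

Step 12. Low turnover in the cross-metathesis between the internal alkene and the hindered 1,1-disubstituted allylic diacetate (non-productive metathesis, catalyst decay) may leave mostly starting material. The fallback builds the diol end by carbonyl chemistry; it sets out from 20 and comes back to the route at 22. Oxidative cleavage of the crotyl alkene of 20 (OsO4 cat., NaIO4, 2,6-lutidine, dioxane/H2O; the electron-poor tetrasubstituted enol triflate alkene should not react) should give the aldehyde (5S)-2,6,6-trimethyl-5-(2-oxoethyl)cyclohex-1-en-1-yl trifluoromethanesulfonate F4. Knoevenagel condensation with dimethyl malonate (TiCl4, pyridine, THF, 0 °C) should give the alkylidene malonate dimethyl 2-{2-[(1S)-2,2,4-trimethyl-3-(trifluoromethanesulfonyloxy)cyclohex-3-en-1-yl]ethylidene}propanedioate F5. Reduction of both esters (i-Bu2AlH, CH2Cl2, −78 °C) should give 22.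

Further compounds
F1 | step 14 | (1E,3E,5E,7E,9E,11E,13E,15E,17E)-3,7,12,16-tetramethyl-1,18-bis(tributylstannyl)octadeca-1,3,5,7,9,11,13,15,17-nonaene | CCCC[Sn](CCCC)(CCCC)/C=C/C(C)=C/C=C/C(C)=C/C=C/C=C(C)/C=C/C=C(C)/C=C/[Sn](CCCC)(CCCC)CCCC
F2 | step 14 | tributyl{(1E,3E,5E,7E,9E,11E,13E,15E,17E)-3,7,12,16-tetramethyl-18-[(5R)-2,6,6-trimethyl-5-(3-methylbut-2-en-1-yl)cyclohex-1-en-1-yl]octadeca-1,3,5,7,9,11,13,15,17-nonaen-1-yl}stannane | CC(C)=CC[C@H]1CCC(C)=C(/C=C/C(C)=C/C=C/C(C)=C/C=C/C=C(C)/C=C/C=C(C)/C=C/[Sn](CCCC)(CCCC)CCCC)C1(C)C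
F3 | step 7 | (2E,4E,6E,8E,10E,12E,14E,16E)-2,6,11,15-tetramethyl-17-[(5R)-2,6,6-trimethyl-5-(3-methylbut-2-en-1-yl)cyclohex-1-en-1-yl]heptadeca-2,4,6,8,10,12,14,16-octaenal | CC(C)=CC[C@H]1CCC(C)=C(/C=C/C(C)=C/C=C/C(C)=C/C=C/C=C(C)/C=C/C=C(C)/C=O)C1(C)C
F4 | step 12 | (5S)-2,6,6-trimethyl-5-(2-oxoethyl)cyclohex-1-en-1-yl trifluoromethanesulfonate | O=CC[C@@H]1CCC(C)=C(OS(=O)(=O)C(F)(F)F)C1(C)C
F5 | step 12 | dimethyl 2-{2-[(1S)-2,2,4-trimethyl-3-(trifluoromethanesulfonyloxy)cyclohex-3-en-1-yl]ethylidene}propanedioate | COC(=O)C(C(=O)OC)=CC[C@@H]1CCC(C)=C(OS(=O)(=O)C(F)(F)F)C1(C)C
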